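**Retrosynthetic overview**
1. Locants: ring A is the cyclohexene C1(O‑acyl)–C2–C3–C4–C5=C6(CH3); ring B is the cycloheptane C3–C4–C7(CH3)2–C8–C9–C10–C11(CH3)(OH); C3–C4 is the trans ring fusion.
2. Feature the strategy rests on: the ring‑B methylene C10 sits between C9 and the oxygen‑bearing C11. Removing C10 (bonds C10–C11 and C9–C10) turns ring B into the cyclohexanone ring of a trans‑fused octalone with a C11 ketone, so ring B is made by one‑carbon enlargement with Me3SiCHN2.
3. The octalone comes from an enantioselective, para‑selective Diels–Alder reaction of isoprene with 4,4‑dimethylcyclohex‑2‑enone, then C3 epimerisation to the trans fusion.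
4. After the enlargement: C11 ketone → methylidene → Markovnikov hydration (C11 carbinol); C1=C6 → C1 ketone → C5=C6 enone → C1 allylic alcohol; Mitsunobu inversion at C1 with silyl‑protected isovanillic acid; desilylation.
5. Ring order: ring A together with the six‑membered forerunner of ring B (step 1), then ring B by expansion (step 3).

Key step: step 3

Assumption: the sense of induction in step 1 is taken from the usual pre‑transition‑state model of cationic oxazaborolidines with 2‑cyclohexenones; if the opposite enantiomer forms, the (R)‑catalyst is used under the same conditions.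

**Step 1**
Reactants: 1 4,4‑dimethylcyclohex‑2‑en‑1‑one; 2 isoprene
Product: 3 (4aR,8aS)‑4,4,6‑trimethyl‑3,4,4a,5,8,8a‑hexahydronaphthalen‑1(2H)‑one (cis‑fused octalone)
Conditions: (S)‑3,3‑diphenyl‑1‑(o‑tolyl)tetrahydro‑1H,3H‑pyrrolo[1,2‑c][1,3,2]oxazaborole (20 mol%), AlBr3 (16 mol%), isoprene (5 equiv), CH2Cl2, −40 → −20 °C
Reagents that add atoms: none
Why: Lewis‑acid‑catalysed asymmetric Diels–Alder reaction, in which the isoprene CH2 next to the methyl‑bearing carbon bonds to the enone β‑carbon C4 (para adduct, CH3 on C6), suprafacial addition gives the cis fusion, and the catalyst‑bound enone (boron syn to C3–H, C3=C4 stacked on one phenyl group) is attacked on its open face so that C4 should be set as 4aR.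

**Step 2**
Reactants: 3 cis‑fused octalone
Product: 4 (4aR,8aR)‑4,4,6‑trimethyl‑3,4,4a,5,8,8a‑hexahydronaphthalen‑1(2H)‑one (trans‑fused octalone)
Conditions: NaOMe (0.2 equiv), MeOH, 25 °C
Reagents that add atoms: none
Why: base‑mediated epimerisation through the C3 enolate should favour the trans‑fused 1‑decalone‑type ketone with both fusion bonds equatorial, while the non‑enolisable C4 keeps its configuration.

**Step 3**
Reactants: 4 trans‑fused octalone; 5 trimethylsilyldiazomethane
Product: 7 (4aR,9aR)‑2,9,9‑trimethyl‑1,4,4a,6,7,8,9,9a‑octahydro‑5H‑benzo[7]annulen‑5‑one, via α‑silyl ketone 6 (not isolated)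
Conditions: Me3SiCHN2 (1.3 equiv), BF3·OEt2 (1.3 equiv), CH2Cl2, −78 → −30 °C; then 1 M HCl, THF, 0 °C
Reagents that add atoms: none
Why: BF3 activates the C11 carbonyl, the diazo carbon of 5 adds to it, and loss of N2 from the β‑oxido diazonium ion with a concerted 1,2‑shift of C9 from C11 to the new carbon C10 forms C10–C11 and C9–C10 and gives α‑silyl ketone 6, whose C10–Si bond is cleaved by acid to leave the C10 methylene. The closest known reaction is the Lewis‑acid‑promoted homologation of cyclic ketones with trimethylsilyldiazomethane, a Tiffeneau–Demjanov‑type rearrangement. Ring B is closed not by cyclisation but by ring enlargement, the six‑membered ketone ring becoming the seven‑membered ring through the 1,2‑alkyl shift. No stereocentre is created (C10 ends as CH2 and the migrating C9 is CH2), and C3 and C4 keep the configurations of steps 1 and 2 because the fusion bonds are not involved and the medium is not basic. The step needs migration of the methylene C9 in preference to the ring‑fusion methine C3; the bulky Me3Si group should add with N2 antiperiplanar to the less hindered C9–C11 bond, away from the branched C3 side. A second homologation is held back by the silyl group on C10 of 6.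

**Step 4**
Reactants: 7 trans‑fused cycloheptanone
Product: 8 (4aR,9aR)‑2,9,9‑trimethyl‑5‑methylidene‑4,4a,5,6,7,8,9,9a‑octahydro‑1H‑benzo[7]annulene
Conditions: Cp2TiMe2 (2.5 equiv), toluene, 70 °C, dark
Reagents that add atoms: dimethyltitanocene Cp2TiMe2, C[Ti](C)(C1C=CC=C1)C1C=CC=C1
Why: Petasis methylenation (Cp2Ti=CH2, oxatitanacyclobutane, cycloreversion) converts the hindered C11 ketone into the methylidene without base, so the enolisable C3 centre is not epimerised.

**Step 5**
Reactants: 8 methylidene diene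
Product: 10 (4aR,5R,9aR)‑2,5,9,9‑tetramethyl‑4,4a,5,6,7,8,9,9a‑octahydro‑1H‑benzo[7]annulen‑5‑ol, via tertiary hydroperoxide 9 (not isolated)
Conditions: Co(acac)2 (20 mol%), PhSiH3 (2 equiv), O2 (1 atm), THF, 0 → 25 °C; then PPh3 (1.5 equiv)
Reagents that add atoms: dioxygen, O=O
Why: Mukaiyama hydration by hydrogen‑atom transfer: H adds to the unhindered methylidene CH2 faster than to the trisubstituted C1=C6 alkene, and the tertiary C11 radical should be trapped by O2 on the exposed face anti to the C3–C4 bond, which stands nearly perpendicular to the radical plane in the twist‑chair of ring B, so that the C11 oxygen ends cis to H3 (C11 R) and the methyl trans; a methyl nucleophile adding to ketone 7 would use the same exposed face and give the C11 epimer, which is why oxygen and not carbon is introduced last.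

**Step 6**
Reactants: 10 tertiary alcohol
Product: 12 (4aR,5R,9aR)‑2,5,9,9‑tetramethyldecahydro‑1H‑benzo[7]annulene‑3,5‑diol (C1/C6 diastereomer mixture), via alkylborane 11 (not isolated)
Conditions: BH3·THF (3 equiv), THF, 0 → 25 °C; then 3 M NaOH, 30% H2O2, 0 → 25 °C
Reagents that add atoms: hydrogen peroxide, OO
Why: hydroboration–oxidation puts boron on the less substituted C1 by syn anti‑Markovnikov addition and oxidation with retention gives the C1 alcohol; the uncontrolled configurations at C1 and C6 are both erased later (C1 ketone, C6 sp2).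

**Step 7**
Reactants: 12 diol
Product: 13 (4aR,5R,9aR)‑5‑hydroxy‑2,5,9,9‑tetramethyl‑1,2,4,4a,5,6,7,8,9,9a‑decahydro‑3H‑benzo[7]annulen‑3‑one (C6 epimers)
Conditions: (n‑Pr)4N[RuO4] (5 mol%), NMO (1.5 equiv), 4 Å MS, CH2Cl2, 25 °C
Reagents that add atoms: none
Why: Ley–Griffith oxidation takes the secondary C1 alcohol to the ketone, and the tertiary C11 alcohol cannot be oxidised.

**Step 8**
Reactants: 13 hydroxy ketone
Product: 16 (4aR,5R,9aR)‑5‑hydroxy‑2,5,9,9‑tetramethyl‑4,4a,5,6,7,8,9,9a‑octahydro‑3H‑benzo[7]annulen‑3‑one, via bis‑silyl enol ether 14 (not isolated), via enone silyl ether 15 (not isolated)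
Conditions: TMSOTf (2.5 equiv), Et3N (4 equiv), CH2Cl2, 0 → 25 °C; then Pd(OAc)2 (10 mol%), O2 (1 atm), DMSO, 25 °C; then 1 M HCl, THF, 0 °C
Reagents that add atoms: none
Why: Saegusa–Ito desaturation: equilibrating silylation should give the more substituted C1=C6 enol ether (and the C11 silyl ether), the palladium enolate at C6 undergoes syn β‑hydride elimination toward C5 to give the conjugated C5=C6 enone, O2 reoxidises palladium, and dilute acid frees the tertiary alcohol.

**Step 9**
Reactants: 16 hydroxy enone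
Product: 17 (3S,4aR,5R,9aR)‑2,5,9,9‑tetramethyl‑4,4a,5,6,7,8,9,9a‑octahydro‑3H‑benzo[7]annulene‑3,5‑diol
Conditions: NaBH4 (1.2 equiv), CeCl3·7H2O (1.2 equiv), MeOH, −40 °C
Reagents that add atoms: none
Why: Luche 1,2‑reduction, in which hydride should add axially to C1 on the face of the axial H3 (as in carvone → cis‑carveol), giving the pseudo‑equatorial C1–OH cis to C11, i.e. the C1 epimer needed for inversion.

**Step 10**
Reactants: 18 isovanillic acid
Product: 20 3‑[(tert‑butyldimethylsilyl)oxy]‑4‑methoxybenzoic acid, via bis‑silyl derivative 19 (not isolated)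
Conditions: TBSCl (2.3 equiv), imidazole (5 equiv), DMF, 25 °C; then AcOH/THF/H2O (3:1:1), 25 °C
Reagents that add atoms: tert‑butyldimethylsilyl chloride, CC(C)(C)[Si](C)(C)Cl
Why: silylation of phenol and acid followed by selective hydrolysis of the labile silyl ester masks the phenol, which would otherwise compete as a Mitsunobu nucleophile.

**Step 11**
Reactants: 17 allylic alcohol; 20 silyl‑protected isovanillic acid
Product: 21 (3R,4aR,5R,9aR)‑5‑hydroxy‑2,5,9,9‑tetramethyl‑4,4a,5,6,7,8,9,9a‑octahydro‑3H‑benzo[7]annulen‑3‑yl 3‑[(tert‑butyldimethylsilyl)oxy]‑4‑methoxybenzoate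
Conditions: PPh3 (1.5 equiv), DIAD (1.5 equiv), THF, 0 → 25 °C
Reagents that add atoms: none
Why: Mitsunobu esterification, in which the carboxylate displaces the C1 alkoxyphosphonium by SN2 with inversion (3S → 3R, ester oxygen cis to H3); the tertiary C11 alcohol does not react and SN2′ attack at C5 is disfavoured by the substitution at C4 and C7.

**Step 12**
Reactants: 21 silyl‑protected ester
Product: 22 CNP0210711.2, (3R,4aR,5R,9aR)‑5‑hydroxy‑2,5,9,9‑tetramethyl‑4,4a,5,6,7,8,9,9a‑octahydro‑3H‑benzo[7]annulen‑3‑yl 3‑hydroxy‑4‑methoxybenzoate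
Conditions: Bu4NF (1.1 equiv), AcOH (1.2 equiv), THF, 0 °C
Reagents that add atoms: none
Why: fluoride cleavage of the aryl silyl ether, buffered with acetic acid, should leave the allylic ester and the tertiary alcohol untouched.

**Compound list**
1 | 4,4‑dimethylcyclohex‑2‑en‑1‑one | CC1(C)CCC(=O)C=C1 | starting material
2 | isoprene | C=CC(C)=C | starting material
3 | (4aR,8aS)‑4,4,6‑trimethyl‑3,4,4a,5,8,8a‑hexahydronaphthalen‑1(2H)‑one (cis‑fused) | O=C1CCC(C)(C)[C@@H]2CC(C)=CC[C@H]12 | intermediate
4 | (4aR,8aR)‑4,4,6‑trimethyl‑3,4,4a,5,8,8a‑hexahydronaphthalen‑1(2H)‑one (trans‑fused, key‑step precursor) | O=C1CCC(C)(C)[C@@H]2CC(C)=CC[C@@H]12 | intermediate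
5 | trimethylsilyldiazomethane | C[Si](C)(C)C=[N+]=[N-] | starting material
6 | (4aR,9aR)‑2,9,9‑trimethyl‑6‑(trimethylsilyl)‑1,4,4a,6,7,8,9,9a‑octahydro‑5H‑benzo[7]annulen‑5‑one (C10 epimers) | O=C1C([Si](C)(C)C)CCC(C)(C)[C@@H]2CC(C)=CC[C@@H]12 | intermediate (not isolated)
7 | (4aR,9aR)‑2,9,9‑trimethyl‑1,4,4a,6,7,8,9,9a‑octahydro‑5H‑benzo[7]annulen‑5‑one (key‑step product) | O=C1CCCC(C)(C)[C@@H]2CC(C)=CC[C@@H]12 | intermediate
8 | (4aR,9aR)‑2,9,9‑trimethyl‑5‑methylidene‑4,4a,5,6,7,8,9,9a‑octahydro‑1H‑benzo[7]annulene | C=C1CCCC(C)(C)[C@@H]2CC(C)=CC[C@@H]12 | intermediate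
9 | (4aR,5R,9aR)‑5‑hydroperoxy‑2,5,9,9‑tetramethyl‑4,4a,5,6,7,8,9,9a‑octahydro‑1H‑benzo[7]annulene | CC1=CC[C@@H]2[C@@H](C1)C(C)(C)CCC[C@@]2(C)OO | intermediate (not isolated)
10 | (4aR,5R,9aR)‑2,5,9,9‑tetramethyl‑4,4a,5,6,7,8,9,9a‑octahydro‑1H‑benzo[7]annulen‑5‑ol | CC1=CC[C@@H]2[C@@H](C1)C(C)(C)CCC[C@@]2(C)O | intermediate
11 | C1 alkylborane of 10 (drawn as RBH2; C1/C6 configuration not controlled) | CC1C(B)C[C@@H]2[C@@H](C1)C(C)(C)CCC[C@@]2(C)O | intermediate (not isolated)
12 | (4aR,5R,9aR)‑2,5,9,9‑tetramethyldecahydro‑1H‑benzo[7]annulene‑3,5‑diol (C1/C6 configuration not controlled) | CC1C(O)C[C@@H]2[C@@H](C1)C(C)(C)CCC[C@@]2(C)O | intermediate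
13 | (4aR,5R,9aR)‑5‑hydroxy‑2,5,9,9‑tetramethyl‑1,2,4,4a,5,6,7,8,9,9a‑decahydro‑3H‑benzo[7]annulen‑3‑one (C6 epimers) | CC1C(=O)C[C@@H]2[C@@H](C1)C(C)(C)CCC[C@@]2(C)O | intermediate
14 | C1=C6 trimethylsilyl enol ether, C11 trimethylsilyl ether of 13 | CC1=C(O[Si](C)(C)C)C[C@@H]2[C@@H](C1)C(C)(C)CCC[C@@]2(C)O[Si](C)(C)C | intermediate (not isolated)
15 | C11 trimethylsilyl ether of 16 | O=C1C[C@@H]2[C@@H](C=C1C)C(C)(C)CCC[C@@]2(C)O[Si](C)(C)C | intermediate (not isolated)
16 | (4aR,5R,9aR)‑5‑hydroxy‑2,5,9,9‑tetramethyl‑4,4a,5,6,7,8,9,9a‑octahydro‑3H‑benzo[7]annulen‑3‑one | O=C1C[C@@H]2[C@@H](C=C1C)C(C)(C)CCC[C@@]2(C)O | intermediate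
17 | (3S,4aR,5R,9aR)‑2,5,9,9‑tetramethyl‑4,4a,5,6,7,8,9,9a‑octahydro‑3H‑benzo[7]annulene‑3,5‑diol | O[C@H]1C[C@@H]2[C@@H](C=C1C)C(C)(C)CCC[C@@]2(C)O | intermediate
18 | isovanillic acid | COc1ccc(C(=O)O)cc1O | starting material
19 | tert‑butyldimethylsilyl 3‑[(tert‑butyldimethylsilyl)oxy]‑4‑methoxybenzoate | COc1ccc(C(=O)O[Si](C)(C)C(C)(C)C)cc1O[Si](C)(C)C(C)(C)C | intermediate (not isolated)
20 | 3‑[(tert‑butyldimethylsilyl)oxy]‑4‑methoxybenzoic acid | COc1ccc(C(=O)O)cc1O[Si](C)(C)C(C)(C)C | intermediate
21 | silyl‑protected ester (3R,4aR,5R,9aR) | COc1ccc(C(=O)O[C@@H]2C[C@@H]3[C@@H](C=C2C)C(C)(C)CCC[C@@]3(C)O)cc1O[Si](C)(C)C(C)(C)C | intermediate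
22 | CNP0210711.2 | COc1ccc(C(=O)O[C@@H]2C[C@@H]3[C@@H](C=C2C)C(C)(C)CCC[C@@]3(C)O)cc1O | target

**Step count**
Total steps: 12. Longest linear sequence: 11 (steps 1–9, 11, 12); step 10 is the side branch.

**Three steps most likely to fail**

Step 3 (key step). The ring‑fusion carbon C3 may migrate in competition with C9, which would put the new carbon between C11 and C3; the diazonium betaine may also close to an epoxide, or a second homologation may occur. The fallback sets out from 4 and fixes the regiochemistry by enolate formation instead of migratory aptitude. Kinetic deprotonation at C9 with LiN(i‑Pr)2 and Me3SiCl (THF, −78 °C) gives the C9=C11 silyl enol ether F1. Cyclopropanation of this electron‑rich alkene with Et2Zn and CH2I2 (CH2Cl2, 0 °C) gives the siloxycyclopropane F2. FeCl3 in DMF at 0 °C cleaves the C9–C11 bond oxidatively to the β‑chloro cycloheptanone F3, and NaOAc in MeOH at 60 °C eliminates HCl to the cycloheptenone F4. Conjugate reduction of the C9=C10 enone with [(Ph3P)CuH]6 in wet benzene comes back to the route at 7.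

Step 1. The γ,γ‑disubstituted enone may turn over slowly at the chiral catalyst, so that an achiral background reaction and diene polymerisation lower conversion and enantiomeric purity. The fallback sets out from 1 and 2: the achiral AlCl3‑promoted Diels–Alder reaction (0.3 equiv, toluene, 40 °C) gives the racemic cis‑fused octalone F5, and NaOMe in MeOH equilibrates it to the racemic trans‑fused octalone F6. Preparative chromatography on a cellulose tris(3,5‑dimethylphenylcarbamate) phase resolves F6, and the (4aR,8aR) enantiomer re‑enters the route as 4.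

Step 5. O2 may capture the planar C11 radical with little facial discrimination, giving the C11 epimer, and hydrogen‑atom transfer to the C1=C6 alkene may lead to over‑hydration. The fallback sets out from 8 and uses ionic Markovnikov hydration. Hg(OAc)2 (1.05 equiv, THF/H2O, 0 °C) reacts selectively at the 1,1‑disubstituted alkene and water should attack C11 on the exposed face, giving the organomercurial F7. NaBH4 in aqueous NaOH then reduces the C–Hg bond and the route is rejoined at 10; any C11 epimer is removed there by chromatography.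

**Further compounds**
F1 | step 3 | C9=C11 trimethylsilyl enol ether of 4 | C[Si](C)(C)OC1=CCC(C)(C)[C@@H]2CC(C)=CC[C@@H]12
F2 | step 3 | siloxycyclopropane (C10 bridging C9 and C11; cyclopropane configuration not controlled) | C[Si](C)(C)OC12CC1CC(C)(C)[C@@H]3CC(C)=CC[C@@H]23
F3 | step 3 | β‑chloro cycloheptanone (C9 chloride of 7) | O=C1CC(Cl)CC(C)(C)[C@@H]2CC(C)=CC[C@@H]12
F4 | step 3 | C9=C10 cycloheptenone | O=C1C=CCC(C)(C)[C@@H]2CC(C)=CC[C@@H]12
F5 | step 1 | racemic cis‑fused octalone | O=C1CCC(C)(C)[C@@H]2CC(C)=CC[C@H]12.O=C1CCC(C)(C)[C@H]2CC(C)=CC[C@@H]12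
F6 | step 1 | racemic trans‑fused octalone | O=C1CCC(C)(C)[C@@H]2CC(C)=CC[C@@H]12.O=C1CCC(C)(C)[C@H]2CC(C)=CC[C@H]12
F7 | step 5 | C11 hydroxy organomercurial acetate | CC1=CC[C@@H]2[C@@H](C1)C(C)(C)CCC[C@@]2(C[Hg]OC(C)=O)O
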